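The biflavone is cut through ring A'' of the 6''-aryloxyflavone. In that ring the ether-bearing C6'' lies between the oxygenated C5'' and C7'', the pattern of a 2-aryloxymalonyl unit. C8'' and C4a'' map onto the methyl carbon and C5 of a 6-methyl-4-pyranone that itself becomes ring C''. One operation, a double C-acylation of the pyranone dienolate by a genkwanin-derived aryloxymalonate, forms C7''–C8'' and C5''–C4a'' and aromatises ring A''. The malonate is used as its bis(2,4,6-trichlorophenyl) ester: a dialkyl ester would only quench the dienolate through its acidic C–H, whereas the aryl ester releases a ketene. Selective 7''-O-methylation and debenzylation finish the synthesis.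

Key step: step 6

Remark: the target has no stereocentre, so it is a single achiral compound and no step has to control configuration.
Remark: unprimed and single-primed locants refer to the genkwanin unit, double- and triple-primed locants to the 6''-linked flavone.
Assumption: genkwanin (apigenin 7-methyl ether) is bought as such.
Assumption: salts and enolates formed by simple deprotonation of a numbered compound count as forms of that compound and carry no number of their own.

Step 1
Reactants: 1 genkwanin (5,4'-dihydroxy-7-methoxyflavone); 2 diethyl bromomalonate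
Product: 3 diethyl 2-[4-(5-hydroxy-7-methoxy-4-oxo-4H-chromen-2-yl)phenoxy]malonate
Conditions: 2 (1.1 equiv), K2CO3 (1.2 equiv), DMF, 40 °C
Reagents that add atoms: none
Why: Williamson-type SN2 O-alkylation by the reactive α-bromo diester should occur only at the 4'-phenoxide, because the 5-OH is held in a hydrogen bond to the C4 carbonyl and is a poor nucleophile.

Step 2
Reactants: 3 diethyl 2-[4-(5-hydroxy-7-methoxy-4-oxo-4H-chromen-2-yl)phenoxy]malonate
Product: 4 2-[4-(5-hydroxy-7-methoxy-4-oxo-4H-chromen-2-yl)phenoxy]malonic acid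
Conditions: LiOH·H2O (6 equiv), THF–H2O, 0 °C → rt; then 1 M HCl, 0 °C
Reagents that add atoms: lithium hydroxide, [Li+].[OH-]
Why: Saponification of both malonate esters should proceed at room temperature, where the flavone ring and the aryl ethers are stable, and cold acidification avoids decarboxylation of the malonic acid.

Step 3
Reactants: 4 2-[4-(5-hydroxy-7-methoxy-4-oxo-4H-chromen-2-yl)phenoxy]malonic acid
Product: 5 bis(2,4,6-trichlorophenyl) 2-[4-(5-hydroxy-7-methoxy-4-oxo-4H-chromen-2-yl)phenoxy]malonate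
Conditions: 2,4,6-trichlorophenol (2.2 equiv), DCC (2.2 equiv), THF, 0 °C → rt
Reagents that add atoms: 2,4,6-trichlorophenol, Oc1c(Cl)cc(Cl)cc1Cl
Why: Carbodiimide active-ester formation should esterify both carboxyl groups, since the chelated 5-OH cannot compete with the excess trichlorophenol and the low temperature limits N-acylurea formation and decarboxylation.

Step 4
Reactants: 6 acetylacetone (pentane-2,4-dione); 7 methyl 4-(benzyloxy)benzoate
Product: 8 1-[4-(benzyloxy)phenyl]hexane-1,3,5-trione
Conditions: 6 (2.0 equiv), LDA (4.2 equiv), THF, −78 → 0 °C; then 7 (1.0 equiv), 0 °C → rt; 1 M HCl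
Reagents that add atoms: none
Why: Claisen acylation of the acetylacetone 1,3-dianion should take place at its more nucleophilic terminal carbon with the non-enolisable aryl ester, the excess dianion absorbing the acidic proton of the triketone.

Step 5
Reactants: 8 1-[4-(benzyloxy)phenyl]hexane-1,3,5-trione
Product: 9 2-[4-(benzyloxy)phenyl]-6-methyl-4H-pyran-4-one
Conditions: p-TsOH·H2O (10 mol %), toluene, reflux (Dean–Stark)
Reagents that add atoms: none
Why: Acid-catalysed cyclodehydration of the 1,3,5-triketone (enol oxygen onto the terminal carbonyl, then loss of water) should give the γ-pyranone, and catalytic sulfonic acid leaves the benzyl aryl ether intact.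

Step 6
Reactants: 5 bis(2,4,6-trichlorophenyl) 2-[4-(5-hydroxy-7-methoxy-4-oxo-4H-chromen-2-yl)phenoxy]malonate; 9 2-[4-(benzyloxy)phenyl]-6-methyl-4H-pyran-4-one
Product: 12 2-[4-(benzyloxy)phenyl]-5,7-dihydroxy-6-[4-(5-hydroxy-7-methoxy-4-oxo-4H-chromen-2-yl)phenoxy]-4H-chromen-4-one (4'''-O-benzyl-7''-O-demethyl target), via aryloxyketene 10 (not isolated), via keto ester 11 (not isolated)
Conditions: 9 (1.5 equiv), LiHMDS (3.6 equiv), THF, −78 °C; then 5 (1.0 equiv) in THF, −78 °C → rt; then 60 °C; 1 M HCl
Reagents that add atoms: none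
Why: Proposed new method: the excess base converts 5 into its malonate enolate, which expels 2,4,6-trichlorophenoxide (E1cB) to give ketene 10, and the lithium dienolate of 9, whose charge sits only on the methyl carbon, C5 and O4, adds through its exocyclic carbon to the ketene carbon (C7''–C8'') to give keto ester 11. Deprotonation of the new CH2 of 11 regenerates a dienolate whose α-carbon is pyranone C5, which attacks the remaining activated ester carbonyl (directly or after the same aryloxide loss) in a 6-exo-trig Dieckmann-type closure (C5''–C4a''), and double enolisation of the resulting cyclic triketone aromatises ring A''. The closest known reactions are the malonate/acetonedicarboxylate Claisen route to phloroglucinols, the Claisen cyclisation of polyketo esters to acylphloroglucinols and the cyclocondensation of bis(2,4,6-trichlorophenyl) malonates with 1,3-dinucleophiles, none of which uses a methylpyranone as C,C-dinucleophile. No stereocentre is formed. The step needs C- rather than O-acylation and reaction at C5 rather than C3: O-acylated species are themselves active esters and can pass the acyl group on, C3 carries no dienolate charge, and only the methyl carbon/C5 pair can close a six-membered ring with the three malonate carbons, which also fixes the aryloxy carbon as C6'' and excludes an 8''-aryloxy isomer. Either order of the two acylations should converge on 12.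

Step 7
Reactants: 12 2-[4-(benzyloxy)phenyl]-5,7-dihydroxy-6-[4-(5-hydroxy-7-methoxy-4-oxo-4H-chromen-2-yl)phenoxy]-4H-chromen-4-one
Product: 13 2-[4-(benzyloxy)phenyl]-5-hydroxy-6-[4-(5-hydroxy-7-methoxy-4-oxo-4H-chromen-2-yl)phenoxy]-7-methoxy-4H-chromen-4-one
Conditions: MeI (1.2 equiv), K2CO3 (1.5 equiv), DMF, rt
Reagents that add atoms: iodomethane, CI
Why: SN2 O-methylation should occur only at 7''-OH, the one phenol not hydrogen-bonded to a C4 carbonyl, so that the chelated 5-OH and 5''-OH stay free with about one equivalent of iodomethane and a weak base.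

Step 8
Reactants: 13 2-[4-(benzyloxy)phenyl]-5-hydroxy-6-[4-(5-hydroxy-7-methoxy-4-oxo-4H-chromen-2-yl)phenoxy]-7-methoxy-4H-chromen-4-one
Product: 14 5-hydroxy-6-[4-(5-hydroxy-7-methoxy-4-oxo-4H-chromen-2-yl)phenoxy]-2-(4-hydroxyphenyl)-7-methoxy-4H-chromen-4-one (target)
Conditions: H2 (1 atm), 10% Pd/C, THF–MeOH, rt
Reagents that add atoms: none
Why: Catalytic hydrogenolysis should cleave the benzyl aryl ether, while the flavone C2=C3 bonds, the diaryl ether and the methyl ethers are normally untouched at 1 atm and room temperature.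

Compound list
1 | genkwanin (5,4'-dihydroxy-7-methoxyflavone) | COc1cc(O)c2c(=O)cc(-c3ccc(O)cc3)oc2c1 | starting material
2 | diethyl bromomalonate | CCOC(=O)C(Br)C(=O)OCC | starting material
3 | diethyl 2-[4-(5-hydroxy-7-methoxy-4-oxo-4H-chromen-2-yl)phenoxy]malonate | CCOC(=O)C(Oc1ccc(-c2cc(=O)c3c(O)cc(OC)cc3o2)cc1)C(=O)OCC | intermediate
4 | 2-[4-(5-hydroxy-7-methoxy-4-oxo-4H-chromen-2-yl)phenoxy]malonic acid | OC(=O)C(Oc1ccc(-c2cc(=O)c3c(O)cc(OC)cc3o2)cc1)C(=O)O | intermediate
5 | bis(2,4,6-trichlorophenyl) 2-[4-(5-hydroxy-7-methoxy-4-oxo-4H-chromen-2-yl)phenoxy]malonate | O=C(Oc1c(Cl)cc(Cl)cc1Cl)C(Oc1ccc(-c2cc(=O)c3c(O)cc(OC)cc3o2)cc1)C(=O)Oc1c(Cl)cc(Cl)cc1Cl | intermediate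
6 | acetylacetone (pentane-2,4-dione) | CC(=O)CC(C)=O | starting material
7 | methyl 4-(benzyloxy)benzoate | COC(=O)c1ccc(OCc2ccccc2)cc1 | starting material
8 | 1-[4-(benzyloxy)phenyl]hexane-1,3,5-trione | CC(=O)CC(=O)CC(=O)c1ccc(OCc2ccccc2)cc1 | intermediate
9 | 2-[4-(benzyloxy)phenyl]-6-methyl-4H-pyran-4-one | Cc1cc(=O)cc(-c2ccc(OCc3ccccc3)cc2)o1 | intermediate
10 | [4-(5-hydroxy-7-methoxy-4-oxo-4H-chromen-2-yl)phenoxy](2,4,6-trichlorophenoxycarbonyl)ketene | O=C=C(Oc1ccc(-c2cc(=O)c3c(O)cc(OC)cc3o2)cc1)C(=O)Oc1c(Cl)cc(Cl)cc1Cl | intermediate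
11 | 2,4,6-trichlorophenyl 4-{6-[4-(benzyloxy)phenyl]-4-oxo-4H-pyran-2-yl}-2-[4-(5-hydroxy-7-methoxy-4-oxo-4H-chromen-2-yl)phenoxy]-3-oxobutanoate | O=C(Cc1cc(=O)cc(-c2ccc(OCc3ccccc3)cc2)o1)C(Oc1ccc(-c2cc(=O)c3c(O)cc(OC)cc3o2)cc1)C(=O)Oc1c(Cl)cc(Cl)cc1Cl | intermediate
12 | 2-[4-(benzyloxy)phenyl]-5,7-dihydroxy-6-[4-(5-hydroxy-7-methoxy-4-oxo-4H-chromen-2-yl)phenoxy]-4H-chromen-4-one | COc1cc(O)c2c(=O)cc(-c3ccc(Oc4c(O)cc5oc(-c6ccc(OCc7ccccc7)cc6)cc(=O)c5c4O)cc3)oc2c1 | intermediate
13 | 2-[4-(benzyloxy)phenyl]-5-hydroxy-6-[4-(5-hydroxy-7-methoxy-4-oxo-4H-chromen-2-yl)phenoxy]-7-methoxy-4H-chromen-4-one | COc1cc(O)c2c(=O)cc(-c3ccc(Oc4c(OC)cc5oc(-c6ccc(OCc7ccccc7)cc6)cc(=O)c5c4O)cc3)oc2c1 | intermediate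
14 | 5-hydroxy-6-[4-(5-hydroxy-7-methoxy-4-oxo-4H-chromen-2-yl)phenoxy]-2-(4-hydroxyphenyl)-7-methoxy-4H-chromen-4-one | COc1cc(O)c2c(=O)cc(-c3ccc(Oc4c(OC)cc5oc(-c6ccc(O)cc6)cc(=O)c5c4O)cc3)oc2c1 | target

Total step count: 8. Longest linear sequence: 6 steps (steps 1, 2, 3, 6, 7, 8); the pyranone branch (steps 4, 5) joins at step 6.

Steps most likely to fail

Step 6 (proposed method). Carbon–carbon bond formation may lose out to proton transfer, O-acylation or oligomerisation of the ketene, or the closure at C5 may stall after the first acylation. The fallback uses known reactions only, sets out from 1 and comes back to the route at 14. Benzylation of the 4'-OH of 1 (BnBr, K2CO3, acetone) should give 4'-O-benzylgenkwanin F1. Iodination directed by the free 5-OH (BnMe3N·ICl2, CaCO3, CH2Cl2–MeOH) should give 4'-O-benzyl-6-iodogenkwanin F2. Benzylation of the chelated 5-OH (BnBr, K2CO3, DMF, 70 °C) should give 5,4'-di-O-benzyl-6-iodo-7-methoxyflavone F3. Ullmann diaryl ether coupling of F3 with the 4'-OH of a second portion of 1 (CuI, picolinic acid, K3PO4, DMSO, 90 °C) should give 5''-O-benzyl-13 F4. The hydrogenolysis conditions of step 8 then remove both benzyl groups of F4 and give 14.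

Step 3. The activated malonic acid may lose carbon dioxide, or the O-acylisourea may rearrange to an N-acylurea before the hindered phenol attacks. The fallback sets out from 4 and comes back at 5. Oxalyl chloride (cat. DMF, CH2Cl2, 0 °C) should convert 4 into 2-[4-(5-hydroxy-7-methoxy-4-oxo-4H-chromen-2-yl)phenoxy]malonyl dichloride F5. Heating F5 with 2,4,6-trichlorophenol in toluene without base, until hydrogen chloride evolution ends, should give 5 by the classical acid chloride route to diaryl malonates.

Step 1. Halogen transfer from the bromomalonate to the electron-rich phenoxide, or a second alkylation of the acidic product, may consume material. The fallback sets out from 1 and comes back at 3. Rh2(OAc)4-catalysed O–H insertion of the carbenoid from diethyl diazomalonate into the 4'-OH of 1 (toluene–1,2-dichloroethane, 80 °C) should form the same aryloxymalonate without base or electrophilic halogen; it makes no new compound.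

Further compounds
F1 | step 6 | 4'-O-benzylgenkwanin (2-[4-(benzyloxy)phenyl]-5-hydroxy-7-methoxy-4H-chromen-4-one) | COc1cc(O)c2c(=O)cc(-c3ccc(OCc4ccccc4)cc3)oc2c1
F2 | step 6 | 4'-O-benzyl-6-iodogenkwanin (2-[4-(benzyloxy)phenyl]-5-hydroxy-6-iodo-7-methoxy-4H-chromen-4-one) | COc1cc2oc(-c3ccc(OCc4ccccc4)cc3)cc(=O)c2c(O)c1I
F3 | step 6 | 5,4'-di-O-benzyl-6-iodo-7-methoxyflavone (5-(benzyloxy)-2-[4-(benzyloxy)phenyl]-6-iodo-7-methoxy-4H-chromen-4-one) | COc1cc2oc(-c3ccc(OCc4ccccc4)cc3)cc(=O)c2c(OCc5ccccc5)c1I
F4 | step 6 | 5''-O-benzyl-13 (5-(benzyloxy)-2-[4-(benzyloxy)phenyl]-6-[4-(5-hydroxy-7-methoxy-4-oxo-4H-chromen-2-yl)phenoxy]-7-methoxy-4H-chromen-4-one) | COc1cc(O)c2c(=O)cc(-c3ccc(Oc4c(OC)cc5oc(-c6ccc(OCc7ccccc7)cc6)cc(=O)c5c4OCc8ccccc8)cc3)oc2c1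
F5 | step 3 | 2-[4-(5-hydroxy-7-methoxy-4-oxo-4H-chromen-2-yl)phenoxy]malonyl dichloride | O=C(Cl)C(Oc1ccc(-c2cc(=O)c3c(O)cc(OC)cc3o2)cc1)C(=O)Cl
F0 | step 1 | none | none
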